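**Retrosynthetic overview**
1. The target comes from global hydrogenolysis of the 8-bromo tetradeca-O-benzyl precursor 16; the bromine at C8 forces ring A of the flavan to react at C6 and leaves in the same step.
2. Key disconnection, upper ring A–CH2: 16 ⇒ α-galloyloxy aldehyde 12 + unprotected phloroglucinol + hydride. Phloroglucinol loses its aromaticity and threefold symmetry in an ortho-quinone methide that is reduced in the flask.
3. Cα–Cβ bond: 12 ⇒ diarylmethane 7 (oxidised by DDQ to a diarylmethylium ion) + 2-oxoethyl gallate 10 under enamine catalysis; both new stereocentres are set here.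
4. C6–CH2Ar bond: 7 ⇒ 8-bromo-octa-O-benzyl-EGCG 5 + 3,4,5-tris(benzyloxy)benzyl alcohol 6 (Friedel–Crafts); 5 ⇒ (−)-epigallocatechin by benzylation, galloylation with acid 3 and bromination.
5. No ring is built: rings A, C and B arrive intact with epigallocatechin; the lower galloyl (step 2), upper ring B (step 4), the upper galloyl (step 7) and upper ring A (step 8) are then attached in that order.

Assumption: 1, 3, 6 and 13 are bought, and the target's descriptors are read from the SMILES as (1R,2S) in the propyl chain and (2R,3R) in the flavan.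

**Step 1**
Reactants: 1 (−)-epigallocatechin
Product: 2 5,7,3′,4′,5′-penta-O-benzyl-(−)-epigallocatechin
Conditions: BnBr (5.5 equiv), K2CO3 (6 equiv), DMF, 0 °C → rt, Ar, degassed
Reagents that add atoms: benzyl bromide, BrCc1ccccc1
Why: Williamson etherification with carbonate alkylates the five phenols but leaves the far less acidic secondary 3-OH free, and the two stereocentres are not involved.

**Step 2**
Reactants: 2 5,7,3′,4′,5′-penta-O-benzyl-(−)-epigallocatechin; 3 3,4,5-tris(benzyloxy)benzoic acid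
Product: 4 octa-O-benzyl-EGCG
Conditions: 3 (1.3 equiv), DCC (1.5 equiv), DMAP (0.3 equiv), CH2Cl2, 0 °C → rt
Reagents that add atoms: none
Why: Steglich esterification, in which DCC activates the acid and DMAP transfers the acyl group to the axial 3-OH with retention, because the C3–O bond is never broken.

**Step 3**
Reactants: 4 octa-O-benzyl-EGCG
Product: 5 8-bromo-octa-O-benzyl-EGCG
Conditions: NBS (1.0 equiv), CH2Cl2, −78 → −20 °C
Reagents that add atoms: N-bromosuccinimide, O=C1CCC(=O)N1Br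
Why: Electrophilic aromatic bromination of 5,7-dialkoxyflavans with NBS goes to C8, so the bromine blocks that position, leaves C6 as the only nucleophilic carbon of ring A and is removed in the last step.

**Step 4**
Reactants: 5 8-bromo-octa-O-benzyl-EGCG; 6 3,4,5-tris(benzyloxy)benzyl alcohol
Product: 7 8-bromo-6-[3,4,5-tris(benzyloxy)benzyl]-octa-O-benzyl-EGCG
Conditions: Bi(OTf)3 (5 mol %), CH2Cl2/HFIP 9:1, 0 °C, slow addition of 6 (1.5 equiv)
Reagents that add atoms: none
Why: Friedel–Crafts benzylation, in which the Lewis acid in a fluorinated alcohol ionises the electron-rich benzylic alcohol and the trioxygenated ring A, blocked at C8, can only be attacked at C6; no stereocentre is formed and the flavan centres are not involved.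

**Step 5**
Reactants: 3 3,4,5-tris(benzyloxy)benzoic acid
Product: 8 allyl 3,4,5-tris(benzyloxy)benzoate
Conditions: allyl bromide (1.2 equiv), K2CO3 (1.5 equiv), DMF, rt
Reagents that add atoms: allyl bromide, C=CCBr
Why: SN2 O-alkylation of the carboxylate gives the allyl ester as a masked 2-oxoethyl ester.

**Step 6**
Reactants: 8 allyl 3,4,5-tris(benzyloxy)benzoate
Product: 10 2-oxoethyl 3,4,5-tris(benzyloxy)benzoate, via secondary ozonide 9 (not isolated)
Conditions: O3, CH2Cl2, −78 °C (stopped at first blue colour); then Me2S, −78 °C → rt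
Reagents that add atoms: ozone, [O-][O+]=O
Why: Ozonolysis with reductive work-up (Criegee mechanism) cleaves the terminal alkene, which reacts with ozone far faster than the benzyl ethers or the ester-deactivated arene, to give the α-acyloxy acetaldehyde.

**Step 7**
Reactants: 7 8-bromo-6-[3,4,5-tris(benzyloxy)benzyl]-octa-O-benzyl-EGCG; 10 2-oxoethyl 3,4,5-tris(benzyloxy)benzoate
Product: 12 (2R,3R)-3-(8-bromo-octa-O-benzyl-EGCG-6-yl)-1-oxo-3-[3,4,5-tris(benzyloxy)phenyl]propan-2-yl 3,4,5-tris(benzyloxy)benzoate, via diarylmethylium ion 11 (not isolated)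
Conditions: DDQ (1.05 equiv), CH2Cl2, −30 °C, 20 min; then 10 (3 equiv), (S)-2-[diphenyl(trimethylsilyloxy)methyl]pyrrolidine (20 mol %), H2O (2 equiv), −30 → 0 °C; used crude after short filtration
Reagents that add atoms: none
Why: SN1-type organocatalytic α-alkylation of an aldehyde in its oxidative form: DDQ abstracts hydride from the doubly benzylic CH2 to give a diarylmethylium ion stabilised by the three ortho/para oxygens of ring A, which is captured by the E-enamine of 10 on the face left open by the diphenyl(silyloxy)methyl group of the (S)-catalyst (C2 becomes R) through an open transition state that places the bulky di-ortho-substituted ring A anti to the enamine C=C–N unit (C3 becomes R), after which hydrolysis frees the catalyst.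

**Step 8**
Reactants: 12 the (2R,3R)-aldehyde; 13 phloroglucinol
Product: 16 8-bromo-tetradeca-O-benzyl derivative of the target (upper ring A free), via benzylic carbinol 14 (not isolated), via ortho-quinone methide 15 (not isolated)
Conditions: 13 (4 equiv), diethyl 2,6-dimethyl-1,4-dihydropyridine-3,5-dicarboxylate (Hantzsch ester, 2 equiv), (PhO)2P(O)OH (10 mol %), THF/MeCN, rt → 40 °C, Ar
Reagents that add atoms: none
Why: Proposed new method: phloroglucinol attacks the protonated aldehyde through any of its three equivalent carbons (Friedel–Crafts hydroxyalkylation), the 2,4,6-trihydroxybenzylic alcohol 14 loses water to the ortho-quinone methide 15, in which the ring has lost both its aromaticity and its threefold symmetry, and the Hantzsch ester transfers hydride to the exocyclic carbon faster than a second phloroglucinol can add, restoring the aromatic triol with a CH2 link and leaving the two existing chain stereocentres untouched (the former aldehyde carbon ends as CH2, so no new centre remains); the closest known reaction type is the three-component reductive alkylation of cyclic 1,3-diones and the hydride reduction of acylphloroglucinols, both condensations followed by reduction of a quinone-methide-like intermediate.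

**Step 9**
Reactants: 16 8-bromo-tetradeca-O-benzyl derivative of the target
Product: 17 CNP0240551.2, (2R,3R)-5,7-dihydroxy-6-[(1R,2S)-2-(3,4,5-trihydroxybenzoyloxy)-1-(3,4,5-trihydroxyphenyl)-3-(2,4,6-trihydroxyphenyl)propyl]-2-(3,4,5-trihydroxyphenyl)chroman-3-yl 3,4,5-trihydroxybenzoate
Conditions: H2 (1 atm), Pd(OH)2/C, Et3N (1.5 equiv), THF/MeOH 1:1, rt; Sephadex LH-20, then reversed-phase HPLC
Reagents that add atoms: none
Why: Heterogeneous hydrogenolysis cleaves the fourteen O-benzyl ethers and the aryl C–Br bond (the amine takes up HBr), while the two esters, the pyran C2–O bond of the cis-flavan and the diarylmethine centre survive these mild conditions, as is usual for benzylated bromo-flavan-3-ols.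

**Compound list**
1 | (−)-epigallocatechin, (2R,3R)-2-(3,4,5-trihydroxyphenyl)chroman-3,5,7-triol | O[C@@H]1Cc2c(O)cc(O)cc2O[C@@H]1c1cc(O)c(O)c(O)c1 | starting material
2 | 5,7,3′,4′,5′-penta-O-benzyl-(−)-epigallocatechin, (2R,3R)-5,7-bis(benzyloxy)-2-[3,4,5-tris(benzyloxy)phenyl]chroman-3-ol | O[C@@H]1Cc2c(OCc3ccccc3)cc(OCc3ccccc3)cc2O[C@@H]1c1cc(OCc2ccccc2)c(OCc2ccccc2)c(OCc2ccccc2)c1 | intermediate
3 | 3,4,5-tris(benzyloxy)benzoic acid | OC(=O)c1cc(OCc2ccccc2)c(OCc2ccccc2)c(OCc2ccccc2)c1 | starting material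
4 | octa-O-benzyl-EGCG, (2R,3R)-5,7-bis(benzyloxy)-2-[3,4,5-tris(benzyloxy)phenyl]chroman-3-yl 3,4,5-tris(benzyloxy)benzoate | O=C(O[C@@H]1Cc2c(OCc3ccccc3)cc(OCc3ccccc3)cc2O[C@@H]1c1cc(OCc2ccccc2)c(OCc2ccccc2)c(OCc2ccccc2)c1)c1cc(OCc2ccccc2)c(OCc2ccccc2)c(OCc2ccccc2)c1 | intermediate
5 | 8-bromo-octa-O-benzyl-EGCG, (2R,3R) | O=C(O[C@@H]1Cc2c(OCc3ccccc3)cc(OCc3ccccc3)c(Br)c2O[C@@H]1c1cc(OCc2ccccc2)c(OCc2ccccc2)c(OCc2ccccc2)c1)c1cc(OCc2ccccc2)c(OCc2ccccc2)c(OCc2ccccc2)c1 | intermediate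
6 | 3,4,5-tris(benzyloxy)benzyl alcohol | OCc1cc(OCc2ccccc2)c(OCc2ccccc2)c(OCc2ccccc2)c1 | starting material
7 | (2R,3R)-8-bromo-5,7-bis(benzyloxy)-6-[3,4,5-tris(benzyloxy)benzyl]-2-[3,4,5-tris(benzyloxy)phenyl]chroman-3-yl 3,4,5-tris(benzyloxy)benzoate | C(c1cc(OCc2ccccc2)c(OCc2ccccc2)c(OCc2ccccc2)c1)c1c(OCc3ccccc3)c(Br)c2c(c1OCc3ccccc3)C[C@@H](OC(=O)c1cc(OCc3ccccc3)c(OCc3ccccc3)c(OCc3ccccc3)c1)[C@@H](c1cc(OCc3ccccc3)c(OCc3ccccc3)c(OCc3ccccc3)c1)O2 | intermediate
8 | allyl 3,4,5-tris(benzyloxy)benzoate | C=CCOC(=O)c1cc(OCc2ccccc2)c(OCc2ccccc2)c(OCc2ccccc2)c1 | intermediate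
9 | (1,2,4-trioxolan-3-yl)methyl 3,4,5-tris(benzyloxy)benzoate, secondary ozonide (not isolated) | O=C(OCC1OCOO1)c1cc(OCc2ccccc2)c(OCc2ccccc2)c(OCc2ccccc2)c1 | intermediate
10 | 2-oxoethyl 3,4,5-tris(benzyloxy)benzoate | O=CCOC(=O)c1cc(OCc2ccccc2)c(OCc2ccccc2)c(OCc2ccccc2)c1 | intermediate
11 | diarylmethylium ion of 7 (cation at the carbon between ring A C6 and the new ring B; not isolated) | [CH+](c1cc(OCc2ccccc2)c(OCc2ccccc2)c(OCc2ccccc2)c1)c1c(OCc3ccccc3)c(Br)c2c(c1OCc3ccccc3)C[C@@H](OC(=O)c1cc(OCc3ccccc3)c(OCc3ccccc3)c(OCc3ccccc3)c1)[C@@H](c1cc(OCc3ccccc3)c(OCc3ccccc3)c(OCc3ccccc3)c1)O2 | intermediate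
12 | (2R,3R)-3-[(2R,3R)-8-bromo-5,7-bis(benzyloxy)-3-{[3,4,5-tris(benzyloxy)benzoyl]oxy}-2-[3,4,5-tris(benzyloxy)phenyl]chroman-6-yl]-1-oxo-3-[3,4,5-tris(benzyloxy)phenyl]propan-2-yl 3,4,5-tris(benzyloxy)benzoate | O=C(O[C@@H](C=O)[C@H](c1cc(OCc2ccccc2)c(OCc2ccccc2)c(OCc2ccccc2)c1)c1c(OCc3ccccc3)c(Br)c2c(c1OCc3ccccc3)C[C@@H](OC(=O)c1cc(OCc3ccccc3)c(OCc3ccccc3)c(OCc3ccccc3)c1)[C@@H](c1cc(OCc3ccccc3)c(OCc3ccccc3)c(OCc3ccccc3)c1)O2)c1cc(OCc2ccccc2)c(OCc2ccccc2)c(OCc2ccccc2)c1 | intermediate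
13 | phloroglucinol (benzene-1,3,5-triol) | Oc1cc(O)cc(O)c1 | starting material
14 | benzylic carbinol from 12 and 13: the aldehyde carbon now bears OH and a 2,4,6-trihydroxyphenyl group (both carbinol epimers; chain centres as in 12; not isolated) | O=C(O[C@@H](C(O)c1c(O)cc(O)cc1O)[C@H](c1cc(OCc2ccccc2)c(OCc2ccccc2)c(OCc2ccccc2)c1)c1c(OCc3ccccc3)c(Br)c2c(c1OCc3ccccc3)C[C@@H](OC(=O)c1cc(OCc3ccccc3)c(OCc3ccccc3)c(OCc3ccccc3)c1)[C@@H](c1cc(OCc3ccccc3)c(OCc3ccccc3)c(OCc3ccccc3)c1)O2)c1cc(OCc2ccccc2)c(OCc2ccccc2)c(OCc2ccccc2)c1 | intermediate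
15 | ortho-quinone methide from 14 by loss of water: 6-alkylidene-3,5-dihydroxycyclohexa-2,4-dien-1-one (chain centres as in 12; not isolated) | O=C(O[C@@H](C=C1C(=O)C=C(O)C=C1O)[C@H](c1cc(OCc2ccccc2)c(OCc2ccccc2)c(OCc2ccccc2)c1)c1c(OCc3ccccc3)c(Br)c2c(c1OCc3ccccc3)C[C@@H](OC(=O)c1cc(OCc3ccccc3)c(OCc3ccccc3)c(OCc3ccccc3)c1)[C@@H](c1cc(OCc3ccccc3)c(OCc3ccccc3)c(OCc3ccccc3)c1)O2)c1cc(OCc2ccccc2)c(OCc2ccccc2)c(OCc2ccccc2)c1 | intermediate
16 | 8-bromo-tetradeca-O-benzyl derivative of the target: (1R,2S) chain on C6 of the (2R,3R)-flavan, all phenols benzylated except the three of the upper 2,4,6-trihydroxyphenyl ring | O=C(O[C@@H](Cc1c(O)cc(O)cc1O)[C@H](c1cc(OCc2ccccc2)c(OCc2ccccc2)c(OCc2ccccc2)c1)c1c(OCc3ccccc3)c(Br)c2c(c1OCc3ccccc3)C[C@@H](OC(=O)c1cc(OCc3ccccc3)c(OCc3ccccc3)c(OCc3ccccc3)c1)[C@@H](c1cc(OCc3ccccc3)c(OCc3ccccc3)c(OCc3ccccc3)c1)O2)c1cc(OCc2ccccc2)c(OCc2ccccc2)c(OCc2ccccc2)c1 | intermediate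
17 | CNP0240551.2, (2R,3R)-5,7-dihydroxy-6-[(1R,2S)-2-(3,4,5-trihydroxybenzoyloxy)-1-(3,4,5-trihydroxyphenyl)-3-(2,4,6-trihydroxyphenyl)propyl]-2-(3,4,5-trihydroxyphenyl)chroman-3-yl 3,4,5-trihydroxybenzoate | O=C(O[C@@H](Cc1c(O)cc(O)cc1O)[C@H](c1cc(O)c(O)c(O)c1)c1c(O)cc2c(c1O)C[C@@H](OC(=O)c1cc(O)c(O)c(O)c1)[C@@H](c1cc(O)c(O)c(O)c1)O2)c1cc(O)c(O)c(O)c1 | target

**Totals and risks**
Total step count: 9. Longest linear sequence: 7 (steps 1, 2, 3, 4, 7, 8, 9 from epigallocatechin; steps 5 and 6 make the side fragment 10).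

Most likely to fail, first: step 7. An α-acyloxy aldehyde is a weak enamine donor, DDQ may also oxidise the flavan C4–H, and the configuration at C3 rests on a steric transition-state model, so the epimer ratio may be modest and needs chromatographic separation. The fallback sets out from 7 and comes back at 17. The same cation 11, made with DDQ, is trapped, with the same catalyst, by commercially available (tert-butyldimethylsilyloxy)acetaldehyde, a proven donor class, to give the α-silyloxy aldehyde F1, whose epimers are more robust to separation. Ionic reductive Friedel–Crafts alkylation of commercially available 1,3,5-tris(benzyloxy)benzene with F1 (BF3·OEt2, Et3SiH, −40 °C) gives the silyl ether F2, and HF·pyridine in THF frees the secondary alcohol F3. Esterification of F3 with acid 3 (DCC, DMAP) gives the fully benzylated bromide F4, which is hydrogenolysed under the step 9 conditions to 17. The gallate is thus put on late and the upper ring A enters as its benzyl ether.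

Second: step 8. The quinone methide 15 may be taken by a second phloroglucinol, may tautomerise to the enol ester, or the α-acyloxy aldehyde may epimerise before it reacts. The fallback sets out from 12 and comes back at 17. 1,3,5-Tris(benzyloxy)benzene is lithiated between two of its alkoxy groups with n-BuLi in THF at 0 °C, and the resulting 2,4,6-tris(benzyloxy)phenyllithium is added to the aldehyde at −78 °C and quenched cold with acetic acid, to limit attack on the esters and acyl shift. This gives the benzylic carbinol F5 as a mixture at the new carbinol carbon, which does not matter. Hydrogenolysis under the step 9 conditions then removes the benzyl groups, the bromine and, once the ortho-hydroxyls are free, the benzylic hydroxyl through the same quinone methide on the palladium surface.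

Third: step 4. C6 is flanked by two benzyloxy groups, the benzyl alcohol can self-condense, and the acid may open the flavan at C2–O. The fallback sets out from 5 and comes back at 12. Commercially available 3,4,5-tris(benzyloxy)benzaldehyde is condensed once with C6 of 5 in the presence of Me3SiOMe and catalytic Me3SiOTf at −78 °C (Friedel–Crafts alkoxyalkylation) to give the diarylmethyl methyl ether F6. F6 is already at the oxidation level of the cation, so under the step 7 conditions trifluoroacetic acid (10 mol %) replaces DDQ, ionises it to 11, and the enamine alkylation with 10 delivers 12.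

**Further compounds**
F1 | step 7 | (2R,3R)-2-(tert-butyldimethylsilyloxy)-3-(8-bromo-octa-O-benzyl-EGCG-6-yl)-3-[3,4,5-tris(benzyloxy)phenyl]propanal | CC(C)(C)[Si](C)(C)O[C@@H](C=O)[C@H](c1cc(OCc2ccccc2)c(OCc2ccccc2)c(OCc2ccccc2)c1)c1c(OCc3ccccc3)c(Br)c2c(c1OCc3ccccc3)C[C@@H](OC(=O)c1cc(OCc3ccccc3)c(OCc3ccccc3)c(OCc3ccccc3)c1)[C@@H](c1cc(OCc3ccccc3)c(OCc3ccccc3)c(OCc3ccccc3)c1)O2
F2 | step 7 | tert-butyldimethylsilyl ether of the (1R,2S)-2-hydroxy-1-[3,4,5-tris(benzyloxy)phenyl]-3-[2,4,6-tris(benzyloxy)phenyl]propyl chain on C6 of 8-bromo-octa-O-benzyl-EGCG | CC(C)(C)[Si](C)(C)O[C@@H](Cc1c(OCc2ccccc2)cc(OCc2ccccc2)cc1OCc1ccccc1)[C@H](c1cc(OCc2ccccc2)c(OCc2ccccc2)c(OCc2ccccc2)c1)c1c(OCc3ccccc3)c(Br)c2c(c1OCc3ccccc3)C[C@@H](OC(=O)c1cc(OCc3ccccc3)c(OCc3ccccc3)c(OCc3ccccc3)c1)[C@@H](c1cc(OCc3ccccc3)c(OCc3ccccc3)c(OCc3ccccc3)c1)O2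
F3 | step 7 | secondary alcohol from F2: (1R,2S)-2-hydroxy-1-[3,4,5-tris(benzyloxy)phenyl]-3-[2,4,6-tris(benzyloxy)phenyl]propyl chain on C6 of 8-bromo-octa-O-benzyl-EGCG | O[C@@H](Cc1c(OCc2ccccc2)cc(OCc2ccccc2)cc1OCc1ccccc1)[C@H](c1cc(OCc2ccccc2)c(OCc2ccccc2)c(OCc2ccccc2)c1)c1c(OCc3ccccc3)c(Br)c2c(c1OCc3ccccc3)C[C@@H](OC(=O)c1cc(OCc3ccccc3)c(OCc3ccccc3)c(OCc3ccccc3)c1)[C@@H](c1cc(OCc3ccccc3)c(OCc3ccccc3)c(OCc3ccccc3)c1)O2
F4 | step 7 | 8-bromo-heptadeca-O-benzyl derivative of the target (tris(benzyloxy)benzoate of F3; (1R,2S) chain, (2R,3R) flavan) | O=C(O[C@@H](Cc1c(OCc2ccccc2)cc(OCc2ccccc2)cc1OCc1ccccc1)[C@H](c1cc(OCc2ccccc2)c(OCc2ccccc2)c(OCc2ccccc2)c1)c1c(OCc3ccccc3)c(Br)c2c(c1OCc3ccccc3)C[C@@H](OC(=O)c1cc(OCc3ccccc3)c(OCc3ccccc3)c(OCc3ccccc3)c1)[C@@H](c1cc(OCc3ccccc3)c(OCc3ccccc3)c(OCc3ccccc3)c1)O2)c1cc(OCc2ccccc2)c(OCc2ccccc2)c(OCc2ccccc2)c1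
F5 | step 8 | benzylic carbinol from 12 and 2,4,6-tris(benzyloxy)phenyllithium (both carbinol epimers; chain centres as in 12) | O=C(O[C@@H](C(O)c1c(OCc2ccccc2)cc(OCc2ccccc2)cc1OCc1ccccc1)[C@H](c1cc(OCc2ccccc2)c(OCc2ccccc2)c(OCc2ccccc2)c1)c1c(OCc3ccccc3)c(Br)c2c(c1OCc3ccccc3)C[C@@H](OC(=O)c1cc(OCc3ccccc3)c(OCc3ccccc3)c(OCc3ccccc3)c1)[C@@H](c1cc(OCc3ccccc3)c(OCc3ccccc3)c(OCc3ccccc3)c1)O2)c1cc(OCc2ccccc2)c(OCc2ccccc2)c(OCc2ccccc2)c1
F6 | step 4 | diarylmethyl methyl ether: 8-bromo-6-{methoxy[3,4,5-tris(benzyloxy)phenyl]methyl}-octa-O-benzyl-EGCG (both epimers at the ether carbon) | COC(c1cc(OCc2ccccc2)c(OCc2ccccc2)c(OCc2ccccc2)c1)c1c(OCc3ccccc3)c(Br)c2c(c1OCc3ccccc3)C[C@@H](OC(=O)c1cc(OCc3ccccc3)c(OCc3ccccc3)c(OCc3ccccc3)c1)[C@@H](c1cc(OCc3ccccc3)c(OCc3ccccc3)c(OCc3ccccc3)c1)O2
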